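**Assumption:** the absolute sense of the two reagent-controlled steps (step 6 with the (4S,5S)-diazaborolidine, step 14 with the (R)-phosphoric acid) is taken from the behaviour of simple substrates; if either proves reversed, the mirror-image reagent is used with no other change.

## The problem

Compound 35 is a single cyclohexane (ring A) with all its complexity on five ring carbons. The ring atoms are labelled C1 (quaternary, bearing CH2OH and the C13 trienyl chain), C2 (CH with the 3-hydroxypropyl arm), C3 (sp2, carrying the exocyclic C(CH3)CHO unit), C4 and C5 (methylenes) and C6 (tertiary methyl carbinol).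

- C6, C1 and C2 are contiguous stereocentres, two of them fully substituted. The C1 CH2OH, the C6 OH and the C2 arm all lie on one face.
- C1 and C2 are neighbours and can be set together in one bond-forming event. C6 is next to C1 and can be relayed from C1 and C2 once the ring exists.
- The chain carbinol is seven bonds from the ring and cannot be relayed. It has to be set by a reagent and brought in convergently, with both trisubstituted chain alkenes E.
- The tetrasubstituted Z-enal is the most fragile group: it can isomerise, and enolisation towards C2–H would epimerise C2.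
- The C6 tertiary alcohol can eliminate and the allylic chain carbinol can ionise, so the closing steps cannot be acidic or strongly basic.
- The enabling feature is that the oxygens on C3 and C6 are 1,4-related. C4 and C5 are therefore both donor carbons: C3/C4 is a methyl ketone enol ether and C6/C5 (with the C6 methyl) is an isopropenyl group.
- The C4–C5 bond can thus only be made by removing electrons. The C1 hydroxymethyl oxygen sits three atoms from C6, where it can deliver the C6 oxygen as a cyclic carbonate.

## Retrosynthesis

**35 to 34.** Four O–Si bonds are cut. All hydroxyls are carried as silicon ethers (two TBS ethers and a di-tert-butylsilylene across the C1 CH2O and C6 O), so one buffered fluoride treatment ends the synthesis. An acetonide would need acid in the presence of the enal, the tertiary alcohol and the allylic carbinol.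

**34 to 33 to 32.** The exocyclic C3=C bond and the aldehyde are cut back to the ring ketone 32 and an isopropenyl nucleophile. Direct olefination of this α-branched ketone with a phosphonopropionate would be sluggish, poorly controlled in geometry and would need a redox correction. Addition of a small organocerium reagent followed by oxidative 1,3-transposition of the tertiary allylic alcohol 33 brings exactly three carbons at the right oxidation level. The forward step must give the Z-enal.

**32 to 23 + 30.** The C(sp3)–C(sp2) bond between chain C2' and C3' is cut. The C1 vinyl group of 23 is a latent primary alkylborane and 30 is an E-alkenyl iodide. Cutting at the trisubstituted alkene by olefination would give poor E control. Carrying the polyene through the oxidative cyclisation would offer it three competing electron-rich alkenes. The union is convergent and the remote carbinol arrives with its configuration set.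

**30 to 28 to 27 to 24 + 25.** The C–I and C–CH3 bonds come from zirconium-catalysed syn carboalumination–iodination of the terminal alkyne 28, which fixes the E geometry. The carbinol C–C bond comes from catalytic asymmetric propargylation of geranial 24 with allenylboronate 25. Three steps from a commercial aldehyde.

**23 to 22 to 21.** This is a protecting-group exchange only. The cyclic carbonate of 21 would not survive the organometallic addition at C3, so it is methanolysed to diol 22 and re-closed as the silylene 23.

**21 to 20 (key).** The C4–C5 bond and the C6–O bond are cut together. Polar alternatives fail because both carbons are donors. Cutting C1–C6 or C2–C3 instead would leave the quaternary centre or the ring oxygens to be installed later (see the alternatives below). The precursor 20 is acyclic, with only the C1/C2 pair of stereocentres. The forward reaction must oxidise only the silyl enol ether, close 6-endo onto the isopropenyl and not the vinyl group, and capture the C6 cation from the face of the C1 CH2O group.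

**20 to 18 to 17 to 16 to 14.** These are functional-group changes on a fixed skeleton: kinetic enol silylation, carbonate installation, PMB removal, and acid to methyl ketone. The tert-butyl carbonate is introduced only after the methyllithium step and after the Lewis-acidic rearrangement, neither of which it would survive. PMB is orthogonal to the TBS ether of the arm.

**14 to 12 (via 13).** The C1–C2 bond is cut by an ester-enolate [3,3] shift. It creates the quaternary centre and its neighbour in one step from an achiral ester, with relative configuration set by alkene and enolate geometry and absolute configuration by a chiral boron controller. Alkylating an enolate to make C1 would have no comparable control.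

**12 to 7 + 11; 7 to 4 to 2 to 1; 11 to 8.** Acid 11 is δ-valerolactone 8 opened and silylated, so the whole C2 arm is present from the start. Dienol 7 comes from the Z-iodide 4 by Negishi coupling with isopropenylzinc chloride 6 (from 5). Iodide 4 comes from mono-PMB butynediol 2 by hydroxyl-directed trans-hydroalumination–iodination. Copper-assisted isopropenyl carbomagnesiation of a monoprotected butynediol reaches the same diene, but leaves the free hydroxyl on the wrong terminus and costs two protecting-group steps.

## Roads not taken

**Alternative 1:** The cut is C1–C6, made as an aldol, with the C6 oxygen closed onto the C1 carboxyl carbon. Keto acid A1 is activated with tosyl chloride; a chiral isothiourea forms an acylammonium enolate that adds to the methyl ketone and lactonises to the cis-fused β-lactone A2.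
- Merits: A1 is achiral and short to make, enantiocontrol is catalytic, and the four-membered ring forces the C1 carbonyl carbon and the C6 oxygen cis. That guarantee is firmer than the conformational bias the chosen plan relies on for C6.
- Weak points: A2 has hydrogen at C1, nothing at C2 and a ketal at C3. C1 would have to be quaternised through a β-lactone enolate that is prone to ring opening. The arm would have to be alkylated at C2, the more hindered α-position of the C3 ketone, whereas kinetic enolisation goes to C4. The aldol onto a ketone to close a six-membered ring is also slower and more reversible than the five-ring cases.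
- Comparison: the chosen plan sets C1 and C2 first and carries the complete arm and the vinyl handle through the cyclisation. Against this it has to set a stoichiometric chiral controller and a less certain key step.

**Alternative 2:** The cuts are C2–C3 and two bonds to a temporary carbonyl. Co2(CO)8 joins the methyl alkyne and the C1 vinyl group of enyne A3 with CO to give the bicyclic enone A4.
- Merits: the cyclopentenone holds the future aldehyde carbon cis to C2, so the Z-enal geometry is built in. This is better than the chosen plan, which depends on rotamer and thermodynamic preferences in the chromate shift. C1 and C6 are locked in the acetonide beforehand.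
- Weak points: A3 already needs both fully substituted stereocentres C1 and C6 in enantiopure form. It is a 1,7-enyne, less favourable than the usual 1,6 case. C2 is set only by facial selectivity of the cycloaddition. The enone must then be cut between carbonyl and methylene, leaving a one-carbon stub on C2 to be extended by two carbons next to a sensitive enal, and the C1 chain still has to be built from a two-carbon handle.
- Comparison: the chosen plan makes no bond it later breaks and needs five steps after the chain union.

**Alternative 3:** The cut is the bond from C1 to its hydroxymethyl carbon. Bu3SnH and an initiator convert the bromomethylsilyl ether of enone A5 into a radical that adds 5-exo to C1 and gives the oxasilolane A6; oxidation of the C–Si bond would reveal the CH2OH.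
- Merits: this is the most reliable of the three. The reaction type is fully established, the tether forces the new carbon cis to the C6 oxygen, and the quaternary centre forms by conjugate radical addition. In precedent it is clearly ahead of the chosen key step.
- Weak points: the carbocycle and the enantiopure tertiary carbinol of A5 must exist beforehand, so the key step builds no ring of the target. A6 has a bare methylene at C2, and the arm must be introduced there with regio- and stereocontrol. The chain handle and the enal remain to be built.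
- Comparison: the chosen plan has to set against its unprecedented tandem the fact that one step closes ring A, installs the C6 oxygen and leaves every substituent of C1 and C2 in place.

Key step: step 11

Abbreviations used in names: TBS = tert-butyldimethylsilyl; PMB = 4-methoxybenzyl; Boc = tert-butoxycarbonyl; 9-BBN = 9-borabicyclo[3.3.1]nonane.

## Route

Step 1
Reactants: 1 but-2-yne-1,4-diol
Product: 2 4-[(4-methoxyphenyl)methoxy]but-2-yn-1-ol
Conditions: NaH (1 equiv), 4-methoxybenzyl chloride (1 equiv), Bu4NI (cat.), 1 (3 equiv), THF/DMF, 0 °C to rt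
Reagents that add atoms: 4-methoxybenzyl chloride, COc1ccc(CCl)cc1
Why: Williamson etherification; the excess of the symmetrical diol should hold the reaction at the monoether, and unreacted diol is washed out with water.

Step 2
Reactants: 2 4-[(4-methoxyphenyl)methoxy]but-2-yn-1-ol
Product: 4 (2Z)-3-iodo-4-[(4-methoxyphenyl)methoxy]but-2-en-1-ol, via cyclic alkenylaluminate 3 (not isolated)
Conditions: NaAlH2(OCH2CH2OCH3)2 (1.5 equiv), THF, 0 °C; EtOAc; then I2, THF, −78 to 0 °C; aq. potassium sodium tartrate
Reagents that add atoms: iodine, II
Why: Hydroxyl-directed trans-hydroalumination of a propargylic alcohol places hydride on C2 and aluminium on C3 in a five-membered chelate; iodination with retention should give the Z-iodide with iodine cis to CH2OH.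

Step 3
Reactants: 4 (2Z)-3-iodo-4-[(4-methoxyphenyl)methoxy]but-2-en-1-ol; 5 isopropenylmagnesium bromide
Product: 7 (2E)-3-{[(4-methoxyphenyl)methoxy]methyl}-4-methylpenta-2,4-dien-1-ol, via isopropenylzinc chloride 6 (not isolated)
Conditions: 5 (3 equiv), ZnCl2 (3 equiv), THF, 0 °C; then 4, Pd(PPh3)4 (5 mol %), THF, rt
Reagents that add atoms: none
Why: Negishi coupling of an alkenyl iodide proceeds with retention, so the isopropenyl group should end cis to CH2OH and the PMB-oxymethyl group trans; the excess organozinc allows for the free hydroxyl.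

Step 4
Reactants: 8 δ-valerolactone
Product: 11 5-[(tert-butyldimethylsilyl)oxy]pentanoic acid, via sodium 5-hydroxypentanoate 9 (not isolated), via silyl ester 10 (not isolated)
Conditions: NaOH (1 equiv), H2O/MeOH, rt, evaporate; TBSCl (2.2 equiv), imidazole, DMF, rt; then THF/H2O, pH 5, rt
Reagents that add atoms: sodium hydroxide, [Na+].[OH-]; tert-butyldimethylsilyl chloride, CC(C)(C)[Si](C)(C)Cl
Why: Saponification opens the lactone, bis-silylation caps both oxygens, and the labile silyl ester is hydrolysed selectively on mildly acidic aqueous treatment while the primary silyl ether stays.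

Step 5
Reactants: 7 (2E)-3-{[(4-methoxyphenyl)methoxy]methyl}-4-methylpenta-2,4-dien-1-ol; 11 5-[(tert-butyldimethylsilyl)oxy]pentanoic acid
Product: 12 (2E)-3-{[(4-methoxyphenyl)methoxy]methyl}-4-methylpenta-2,4-dien-1-yl 5-[(tert-butyldimethylsilyl)oxy]pentanoate
Conditions: N-ethyl-N'-(3-dimethylaminopropyl)carbodiimide hydrochloride, 4-dimethylaminopyridine (cat.), CH2Cl2, 0 °C to rt
Reagents that add atoms: none
Why: Steglich esterification of an unhindered primary allylic alcohol; no stereocentre is involved.

Step 6
Reactants: 12 (2E)-3-{[(4-methoxyphenyl)methoxy]methyl}-4-methylpenta-2,4-dien-1-yl 5-[(tert-butyldimethylsilyl)oxy]pentanoate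
Product: 14 (2S,3R)-2-{3-[(tert-butyldimethylsilyl)oxy]propyl}-3-ethenyl-3-{[(4-methoxyphenyl)methoxy]methyl}-4-methylpent-4-enoic acid, via boron enolate 13 (not isolated)
Conditions: (4S,5S)-2-bromo-1,3-bis{[3,5-bis(trifluoromethyl)phenyl]sulfonyl}-4,5-diphenyl-1,3,2-diazaborolidine (1.2 equiv), iPr2NEt (1.5 equiv), CH2Cl2, −78 °C; then −20 to 4 °C; aqueous work-up
Reagents that add atoms: none
Why: Enantioselective boron-enolate Ireland–Claisen rearrangement; the hindered amine in CH2Cl2 should give the enolate with the side chain cis to the O–B oxygen, and in the chair transition state this chain and the PMB-oxymethyl group (trans on the alkene) are equatorial while the isopropenyl group is axial, which gives the (2S,3R) relative configuration at the new C1–C2 bond. The chiral diazaborolidine shields one enolate face and so sets the absolute configuration of both centres at once; rearrangements of this type are known to build quaternary centres from 3,3-disubstituted allyl esters.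

Step 7
Reactants: 14 (2S,3R)-2-{3-[(tert-butyldimethylsilyl)oxy]propyl}-3-ethenyl-3-{[(4-methoxyphenyl)methoxy]methyl}-4-methylpent-4-enoic acid
Product: 16 (3S,4R)-3-{3-[(tert-butyldimethylsilyl)oxy]propyl}-4-ethenyl-4-{[(4-methoxyphenyl)methoxy]methyl}-5-methylhex-5-en-2-one, via dilithium gem-diolate 15 (not isolated)
Conditions: MeLi (3.5 equiv), Et2O, 0 °C to rt; inverse quench into cold aq. NH4Cl
Reagents that add atoms: methyllithium, [Li]C
Why: Addition of methyllithium to a lithium carboxylate stops at the dilithium gem-diolate, which releases the methyl ketone only on quench; the hindered environment disfavours over-addition, and the silyl and PMB ethers are inert.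

Step 8
Reactants: 16 (3S,4R)-3-{3-[(tert-butyldimethylsilyl)oxy]propyl}-4-ethenyl-4-{[(4-methoxyphenyl)methoxy]methyl}-5-methylhex-5-en-2-one
Product: 17 (3S,4R)-3-{3-[(tert-butyldimethylsilyl)oxy]propyl}-4-ethenyl-4-(hydroxymethyl)-5-methylhex-5-en-2-one
Conditions: 2,3-dichloro-5,6-dicyano-1,4-benzoquinone (1.3 equiv), CH2Cl2/pH 7 phosphate buffer, 0 °C
Reagents that add atoms: none
Why: Oxidative cleavage of a PMB ether through its benzylic cation; isolated alkenes, the ketone and the TBS ether are not affected. The product may sit partly as its five-membered lactol.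

Step 9
Reactants: 17 (3S,4R)-3-{3-[(tert-butyldimethylsilyl)oxy]propyl}-4-ethenyl-4-(hydroxymethyl)-5-methylhex-5-en-2-one
Product: 18 tert-butyl [(2R,3S)-3-acetyl-6-[(tert-butyldimethylsilyl)oxy]-2-ethenyl-2-(prop-1-en-2-yl)hexyl] carbonate
Conditions: di-tert-butyl dicarbonate (1.5 equiv), 4-dimethylaminopyridine (0.2 equiv), Et3N, CH2Cl2, 0 °C to rt
Reagents that add atoms: di-tert-butyl dicarbonate, CC(C)(C)OC(=O)OC(=O)OC(C)(C)C
Why: Nucleophile-catalysed acylation of the primary alcohol; any lactol form should drain through the open hydroxy ketone because the primary hydroxyl is the better nucleophile.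

Step 10
Reactants: 18 tert-butyl [(2R,3S)-3-acetyl-6-[(tert-butyldimethylsilyl)oxy]-2-ethenyl-2-(prop-1-en-2-yl)hexyl] carbonate
Product: 20 tert-butyl [(2R,3S)-6-[(tert-butyldimethylsilyl)oxy]-3-{1-[(tert-butyldimethylsilyl)oxy]ethenyl}-2-ethenyl-2-(prop-1-en-2-yl)hexyl] carbonate, via potassium enolate 19 (not isolated)
Conditions: KN(SiMe3)2 (1.2 equiv) added to 18 and TBSCl (1.5 equiv), THF, −78 °C
Reagents that add atoms: tert-butyldimethylsilyl chloride, CC(C)(C)[Si](C)(C)Cl
Why: Kinetic deprotonation takes the methyl protons, not the hindered C2–H beside the quaternary centre, so C2 is untouched. Trapping in situ keeps the enolate from reaching the carbonate.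

Step 11
Reactants: 20 tert-butyl [(2R,3S)-6-[(tert-butyldimethylsilyl)oxy]-3-{1-[(tert-butyldimethylsilyl)oxy]ethenyl}-2-ethenyl-2-(prop-1-en-2-yl)hexyl] carbonate
Product: 21 (4aS,5S,8aS)-5-{3-[(tert-butyldimethylsilyl)oxy]propyl}-4a-ethenyl-8a-methylhexahydro-4H-1,3-benzodioxine-2,6-dione
Conditions: reticulated vitreous carbon anode, Pt cathode, undivided cell, constant current (2.2 F/mol), Bu4NPF6 (0.1 M), 2,6-lutidine (4 equiv), CH2Cl2/(CF3)2CHOH 20:1, 0 °C, argon
Reagents that add atoms: none
Why: Proposed new method: anodic one-electron oxidation of the silyl enol ether, the most electron-rich π system of 20, gives a radical cation whose C4 terminus is attacked by the CH2 end (C5) of the isopropenyl group, forming C4–C5 and a tertiary radical at C6. Loss of silicon to hexafluoroisopropanol unveils the C3 ketone, a second electron transfer turns the C6 radical into a cation, and the carbonyl oxygen of the tert-butyl carbonate adds to it, after which isobutene is lost. The closest known reactions are the anodic and chemical one-electron oxidative cyclisations of unsaturated silyl enol ethers onto alkenes and, for the termination, the capture of tertiary cations and iodonium ions by homoallylic tert-butyl carbonates; the two have not been combined in one cell. The carbocycle closes 6-endo-trig with respect to both π bonds, favoured over 5-exo because it gives a tertiary radical and avoids attack at a fully substituted carbon. The carbonate ring is a six-membered closure onto the trigonal C6 cation, the counterpart of the 6-exo iodocarbonate cyclisation. C1 and C2 are already set and only C6 is new: in the chair with the C2 arm and the C1 vinyl group equatorial the carbonate-bearing CH2 is axial, so its carbonyl oxygen reaches only the face of C6 on its own side and the cis-fused carbonate with axial methyl results. The step needs oxidation of the enol ether alone (its potential lies well below those of the alkenes, carbonate and silyl ether), attack by the 1,1-disubstituted isopropenyl group and not the far less nucleophilic vinyl group, and capture of the cation ahead of proton loss or solvent addition. The non-nucleophilic medium, the buffer and the intramolecular trap are chosen for the last point.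

Step 12
Reactants: 21 (4aS,5S,8aS)-5-{3-[(tert-butyldimethylsilyl)oxy]propyl}-4a-ethenyl-8a-methylhexahydro-4H-1,3-benzodioxine-2,6-dione
Product: 22 (2S,3S,4S)-2-{3-[(tert-butyldimethylsilyl)oxy]propyl}-3-ethenyl-4-hydroxy-3-(hydroxymethyl)-4-methylcyclohexan-1-one
Conditions: K2CO3 (cat.), MeOH, 0 °C to rt
Reagents that add atoms: none
Why: Base-catalysed transesterification of the cyclic carbonate to dimethyl carbonate and the diol. C2 is not at risk because its equatorial arm is the thermodynamically preferred arrangement, the epimer being syn-diaxial to the C6 methyl.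

Step 13
Reactants: 22 (2S,3S,4S)-2-{3-[(tert-butyldimethylsilyl)oxy]propyl}-3-ethenyl-4-hydroxy-3-(hydroxymethyl)-4-methylcyclohexan-1-one
Product: 23 (4aS,5S,8aS)-2,2-di-tert-butyl-5-{3-[(tert-butyldimethylsilyl)oxy]propyl}-4a-ethenyl-8a-methylhexahydro-4H-1,3,2-benzodioxasilin-6-one
Conditions: tBu2Si(OSO2CF3)2 (1.2 equiv), 2,6-lutidine (3 equiv), CH2Cl2, 0 °C to rt
Reagents that add atoms: di-tert-butylsilyl bis(trifluoromethanesulfonate), CC(C)(C)[Si](OS(=O)(=O)C(F)(F)F)(OS(=O)(=O)C(F)(F)F)C(C)(C)C
Why: Silylene formation on a 1,3-diol; the primary hydroxyl is silylated first and the tertiary one closes the six-membered ring intramolecularly, any hemiketal form of 22 reopening as the diol is consumed.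

Step 14
Reactants: 24 geranial; 25 allenylboronic acid pinacol ester
Product: 27 (4R,5E)-6,10-dimethylundeca-5,9-dien-1-yn-4-ol, via pinacol borate ester 26 (not isolated)
Conditions: (R)-3,3'-bis(2,4,6-triisopropylphenyl)-1,1'-binaphthyl-2,2'-diyl hydrogen phosphate (5 mol %), 4 Å molecular sieves, toluene, −20 °C; aqueous work-up
Reagents that add atoms: none
Why: Chiral phosphoric acid-catalysed propargylation of an aldehyde by an allenylboronate through a closed six-membered transition state; the acid, hydrogen-bonded to a boronate oxygen, should direct attack to the Re face of the enal and give the (R)-carbinol.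

Step 15
Reactants: 27 (4R,5E)-6,10-dimethylundeca-5,9-dien-1-yn-4-ol
Product: 28 tert-butyl{[(4R,5E)-6,10-dimethylundeca-5,9-dien-1-yn-4-yl]oxy}dimethylsilane
Conditions: TBSCl, imidazole, DMF, rt
Reagents that add atoms: tert-butyldimethylsilyl chloride, CC(C)(C)[Si](C)(C)Cl
Why: Standard silylation of a secondary alcohol; it keeps the allylic alkoxide away from the Lewis-acidic aluminium of the next step.

Step 16
Reactants: 28 tert-butyl{[(4R,5E)-6,10-dimethylundeca-5,9-dien-1-yn-4-yl]oxy}dimethylsilane
Product: 30 tert-butyl{[(1E,4R,5E)-1-iodo-2,6,10-trimethylundeca-1,5,9-trien-4-yl]oxy}dimethylsilane, via alkenylalane 29 (not isolated)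
Conditions: AlMe3 (3 equiv), Cp2ZrCl2 (0.25 equiv), H2O (1.5 equiv), CH2Cl2, −25 °C; then I2, THF, −25 to 0 °C
Reagents that add atoms: trimethylaluminium, C[Al](C)C; iodine, II
Why: Zirconium-catalysed syn carboalumination of a terminal alkyne places methyl on the internal carbon and aluminium on the terminus; iodination with retention should give the E-iodide, and the trisubstituted alkenes do not react.

Step 17
Reactants: 23 (4aS,5S,8aS)-2,2-di-tert-butyl-5-{3-[(tert-butyldimethylsilyl)oxy]propyl}-4a-ethenyl-8a-methylhexahydro-4H-1,3,2-benzodioxasilin-6-one; 30 tert-butyl{[(1E,4R,5E)-1-iodo-2,6,10-trimethylundeca-1,5,9-trien-4-yl]oxy}dimethylsilane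
Product: 32 (4aS,5S,8aS)-2,2-di-tert-butyl-5-{3-[(tert-butyldimethylsilyl)oxy]propyl}-4a-[(3E,6R,7E)-6-[(tert-butyldimethylsilyl)oxy]-4,8,12-trimethyltrideca-3,7,11-trien-1-yl]-8a-methylhexahydro-4H-1,3,2-benzodioxasilin-6-one, via B-alkyl borane 31 (not isolated)
Conditions: 9-BBN (1.5 equiv), THF, 0 °C to rt; then 30, Pd(dppf)Cl2 (5 mol %), AsPh3 (10 mol %), Cs2CO3 (3 equiv), DMF/THF/H2O, rt
Reagents that add atoms: none
Why: Anti-Markovnikov hydroboration of the vinyl group followed by B-alkyl Suzuki coupling, which retains the E geometry of the iodide. Hydroboration of a terminal alkene by 9-BBN is faster than reduction of a hindered ketone, and the coupling is run at room temperature.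

Step 18
Reactants: 32 the C3 ketone from step 17; 5 isopropenylmagnesium bromide
Product: 33 the tertiary allylic alcohol in which C3 of 32 carries hydroxyl and prop-1-en-2-yl (C3 epimers, both usable)
Conditions: 5 (4 equiv), anhydrous CeCl3 (4 equiv), THF, −78 to 0 °C; aq. NH4Cl
Reagents that add atoms: none
Why: Organocerium addition to a hindered, enolisable ketone suppresses enolisation, so C2 is not touched. Equatorial attack anti to the axial C1 CH2O group is expected, but the C3 configuration is lost in the next step.

Step 19
Reactants: 33 the tertiary allylic alcohol from step 18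
Product: 34 (2Z)-2-[(4aS,5R,8aS)-2,2-di-tert-butyl-5-{3-[(tert-butyldimethylsilyl)oxy]propyl}-4a-[(3E,6R,7E)-6-[(tert-butyldimethylsilyl)oxy]-4,8,12-trimethyltrideca-3,7,11-trien-1-yl]-8a-methylhexahydro-4H-1,3,2-benzodioxasilin-6-ylidene]propanal
Conditions: pyridinium chlorochromate (3 equiv), 4 Å molecular sieves, CH2Cl2, rt
Reagents that add atoms: pyridinium chlorochromate, [O-][Cr](=O)(=O)Cl.c1cc[nH+]cc1
Why: Babler–Dauben oxidative transposition: the tertiary chromate ester undergoes a [3,3] shift to the primary allylic chromate, which is oxidised to the enal, the aldehyde oxygen coming from the hexavalent chromium reagent. The =CH2 end of the isopropenyl group, smaller than its methyl, should lie on the side of the substituted C2 in the reacting rotamer, so the new CH2O carbon ends cis to C2 (Z). The Z-enal is also the less strained isomer, with the methyl group facing the C4 methylene.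

Step 20
Reactants: 34 the Z-enal from step 19
Product: 35 (2Z)-2-[(2R,3S,4S)-4-hydroxy-3-(hydroxymethyl)-2-(3-hydroxypropyl)-3-[(3E,6R,7E)-6-hydroxy-4,8,12-trimethyltrideca-3,7,11-trien-1-yl]-4-methylcyclohexylidene]propanal
Conditions: HF·pyridine, pyridine/THF, 0 °C to rt
Reagents that add atoms: none
Why: Fluoride cleaves both TBS ethers and the silylene in one operation; the pyridine buffer keeps the medium too mild to ionise the allylic carbinol, eliminate the tertiary alcohol or isomerise the enal.

## Compound list

1 | but-2-yne-1,4-diol | OCC#CCO | starting material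
2 | 4-[(4-methoxyphenyl)methoxy]but-2-yn-1-ol | OCC#CCOCc1ccc(OC)cc1 | intermediate
3 | sodium cyclic alkenylaluminate (five-membered O–Al–C chelate, two 2-methoxyethoxy ligands on Al) | [Na+].COCCO[Al-]1(OCCOC)OCC=C1COCc1ccc(OC)cc1 | intermediate
4 | (2Z)-3-iodo-4-[(4-methoxyphenyl)methoxy]but-2-en-1-ol | OC/C=C(\I)COCc1ccc(OC)cc1 | intermediate
5 | isopropenylmagnesium bromide | CC(=C)[Mg]Br | starting material
6 | isopropenylzinc chloride | CC(=C)[Zn]Cl | intermediate
7 | (2E)-3-{[(4-methoxyphenyl)methoxy]methyl}-4-methylpenta-2,4-dien-1-ol | OC/C=C(\C(C)=C)COCc1ccc(OC)cc1 | intermediate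
8 | δ-valerolactone | O=C1CCCCO1 | starting material
9 | sodium 5-hydroxypentanoate | OCCCCC(=O)[O-].[Na+] | intermediate
10 | tert-butyldimethylsilyl 5-[(tert-butyldimethylsilyl)oxy]pentanoate | CC(C)(C)[Si](C)(C)OCCCCC(=O)O[Si](C)(C)C(C)(C)C | intermediate
11 | 5-[(tert-butyldimethylsilyl)oxy]pentanoic acid | CC(C)(C)[Si](C)(C)OCCCCC(=O)O | intermediate
12 | (2E)-3-{[(4-methoxyphenyl)methoxy]methyl}-4-methylpenta-2,4-dien-1-yl 5-[(tert-butyldimethylsilyl)oxy]pentanoate | CC(C)(C)[Si](C)(C)OCCCCC(=O)OC/C=C(\C(C)=C)COCc1ccc(OC)cc1 | intermediate
13 | boron enolate of 12 (O-bound (4S,5S)-diazaborolidine; side chain cis to O–B) | CC(C)(C)[Si](C)(C)OCCC/C=C(\OB1N(S(=O)(=O)c2cc(cc(c2)C(F)(F)F)C(F)(F)F)[C@@H](c2ccccc2)[C@H](c2ccccc2)N1S(=O)(=O)c1cc(cc(c1)C(F)(F)F)C(F)(F)F)OC/C=C(\C(C)=C)COCc1ccc(OC)cc1 | intermediate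
14 | (2S,3R)-2-{3-[(tert-butyldimethylsilyl)oxy]propyl}-3-ethenyl-3-{[(4-methoxyphenyl)methoxy]methyl}-4-methylpent-4-enoic acid | C=C[C@@](C(C)=C)(COCc1ccc(OC)cc1)[C@H](CCCO[Si](C)(C)C(C)(C)C)C(=O)O | intermediate
15 | dilithium gem-diolate of 16 | C=C[C@@](C(C)=C)(COCc1ccc(OC)cc1)[C@H](CCCO[Si](C)(C)C(C)(C)C)C(C)([O-])[O-].[Li+].[Li+] | intermediate
16 | (3S,4R)-3-{3-[(tert-butyldimethylsilyl)oxy]propyl}-4-ethenyl-4-{[(4-methoxyphenyl)methoxy]methyl}-5-methylhex-5-en-2-one | C=C[C@@](C(C)=C)(COCc1ccc(OC)cc1)[C@H](CCCO[Si](C)(C)C(C)(C)C)C(C)=O | intermediate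
17 | (3S,4R)-3-{3-[(tert-butyldimethylsilyl)oxy]propyl}-4-ethenyl-4-(hydroxymethyl)-5-methylhex-5-en-2-one | C=C[C@@](C(C)=C)(CO)[C@H](CCCO[Si](C)(C)C(C)(C)C)C(C)=O | intermediate
18 | tert-butyl [(2R,3S)-3-acetyl-6-[(tert-butyldimethylsilyl)oxy]-2-ethenyl-2-(prop-1-en-2-yl)hexyl] carbonate | C=C[C@@](C(C)=C)(COC(=O)OC(C)(C)C)[C@H](CCCO[Si](C)(C)C(C)(C)C)C(C)=O | intermediate
19 | potassium enolate of 18 (methyl side) | C=C[C@@](C(C)=C)(COC(=O)OC(C)(C)C)[C@H](CCCO[Si](C)(C)C(C)(C)C)C(=C)[O-].[K+] | intermediate
20 | tert-butyl [(2R,3S)-6-[(tert-butyldimethylsilyl)oxy]-3-{1-[(tert-butyldimethylsilyl)oxy]ethenyl}-2-ethenyl-2-(prop-1-en-2-yl)hexyl] carbonate | C=C[C@@](C(C)=C)(COC(=O)OC(C)(C)C)[C@H](CCCO[Si](C)(C)C(C)(C)C)C(=C)O[Si](C)(C)C(C)(C)C | intermediate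
21 | (4aS,5S,8aS)-5-{3-[(tert-butyldimethylsilyl)oxy]propyl}-4a-ethenyl-8a-methylhexahydro-4H-1,3-benzodioxine-2,6-dione (cis-fused C1/C6 carbonate, C3 ketone) | C=C[C@@]1(COC2=O)[C@H](CCCO[Si](C)(C)C(C)(C)C)C(=O)CC[C@]1(C)O2 | intermediate
22 | (2S,3S,4S)-2-{3-[(tert-butyldimethylsilyl)oxy]propyl}-3-ethenyl-4-hydroxy-3-(hydroxymethyl)-4-methylcyclohexan-1-one | C=C[C@@]1(CO)[C@H](CCCO[Si](C)(C)C(C)(C)C)C(=O)CC[C@]1(C)O | intermediate
23 | (4aS,5S,8aS)-2,2-di-tert-butyl-5-{3-[(tert-butyldimethylsilyl)oxy]propyl}-4a-ethenyl-8a-methylhexahydro-4H-1,3,2-benzodioxasilin-6-one | C=C[C@@]1(CO[Si]2(C(C)(C)C)C(C)(C)C)[C@H](CCCO[Si](C)(C)C(C)(C)C)C(=O)CC[C@]1(C)O2 | intermediate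
24 | geranial | CC(C)=CCC/C(C)=C/C=O | starting material
25 | allenylboronic acid pinacol ester | C=C=CB1OC(C)(C)C(C)(C)O1 | starting material
26 | 2-{[(4R,5E)-6,10-dimethylundeca-5,9-dien-1-yn-4-yl]oxy}-4,4,5,5-tetramethyl-1,3,2-dioxaborolane | C#CC[C@@H](OB1OC(C)(C)C(C)(C)O1)/C=C(\C)CCC=C(C)C | intermediate
27 | (4R,5E)-6,10-dimethylundeca-5,9-dien-1-yn-4-ol | C#CC[C@@H](O)/C=C(\C)CCC=C(C)C | intermediate
28 | tert-butyl{[(4R,5E)-6,10-dimethylundeca-5,9-dien-1-yn-4-yl]oxy}dimethylsilane | C#CC[C@@H](O[Si](C)(C)C(C)(C)C)/C=C(\C)CCC=C(C)C | intermediate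
29 | dimethyl[(1E,4R,5E)-4-[(tert-butyldimethylsilyl)oxy]-2,6,10-trimethylundeca-1,5,9-trien-1-yl]alumane | C[Al](C)/C=C(\C)C[C@@H](O[Si](C)(C)C(C)(C)C)/C=C(\C)CCC=C(C)C | intermediate
30 | tert-butyl{[(1E,4R,5E)-1-iodo-2,6,10-trimethylundeca-1,5,9-trien-4-yl]oxy}dimethylsilane | I/C=C(\C)C[C@@H](O[Si](C)(C)C(C)(C)C)/C=C(\C)CCC=C(C)C | intermediate
31 | 9-{2-[(4aS,5S,8aS)-silylene ketone-4a-yl]ethyl}-9-borabicyclo[3.3.1]nonane (23 with the vinyl group as CH2CH2–B) | C1CCC2CCCC1B2CC[C@@]3(CO[Si]4(C(C)(C)C)C(C)(C)C)[C@H](CCCO[Si](C)(C)C(C)(C)C)C(=O)CC[C@]3(C)O4 | intermediate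
32 | (4aS,5S,8aS)-2,2-di-tert-butyl-5-{3-[(tert-butyldimethylsilyl)oxy]propyl}-4a-[(3E,6R,7E)-6-[(tert-butyldimethylsilyl)oxy]-4,8,12-trimethyltrideca-3,7,11-trien-1-yl]-8a-methylhexahydro-4H-1,3,2-benzodioxasilin-6-one | CC(C)=CCC/C(C)=C/[C@H](O[Si](C)(C)C(C)(C)C)C/C(C)=C/CC[C@@]1(CO[Si]2(C(C)(C)C)C(C)(C)C)[C@H](CCCO[Si](C)(C)C(C)(C)C)C(=O)CC[C@]1(C)O2 | intermediate
33 | tertiary allylic alcohol: 32 with hydroxyl and prop-1-en-2-yl on C3 (C3 epimers, no descriptor drawn there) | CC(C)=CCC/C(C)=C/[C@H](O[Si](C)(C)C(C)(C)C)C/C(C)=C/CC[C@@]1(CO[Si]2(C(C)(C)C)C(C)(C)C)[C@H](CCCO[Si](C)(C)C(C)(C)C)C(O)(C(C)=C)CC[C@]1(C)O2 | intermediate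
34 | (2Z)-2-[(4aS,5R,8aS)-2,2-di-tert-butyl-5-{3-[(tert-butyldimethylsilyl)oxy]propyl}-4a-[(3E,6R,7E)-6-[(tert-butyldimethylsilyl)oxy]-4,8,12-trimethyltrideca-3,7,11-trien-1-yl]-8a-methylhexahydro-4H-1,3,2-benzodioxasilin-6-ylidene]propanal | CC(C)=CCC/C(C)=C/[C@H](O[Si](C)(C)C(C)(C)C)C/C(C)=C/CC[C@@]1(CO[Si]2(C(C)(C)C)C(C)(C)C)[C@H](CCCO[Si](C)(C)C(C)(C)C)/C(=C(/C)C=O)CC[C@]1(C)O2 | intermediate
35 | (2Z)-2-[(2R,3S,4S)-4-hydroxy-3-(hydroxymethyl)-2-(3-hydroxypropyl)-3-[(3E,6R,7E)-6-hydroxy-4,8,12-trimethyltrideca-3,7,11-trien-1-yl]-4-methylcyclohexylidene]propanal (CNP0172524.1) | CC(C)=CCC/C(C)=C/[C@H](O)C/C(C)=C/CC[C@@]1(CO)[C@H](CCCO)/C(=C(/C)C=O)CC[C@]1(C)O | target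

## Step count and risks

Total step count: 20. Longest linear sequence: 16 steps (steps 1–3, 5–13, 17–20); step 4 and steps 14–16 are side branches.

**Step 11 (key step, the only proposed new method).** The most likely failure is loss of the C6 cation by proton loss to ring or exocyclic alkenes before the carbonate closes, or incomplete second oxidation so that the C6 radical is quenched. Both leave the ring formed but C6 without its oxygen. Less likely are closure onto the vinyl group or protodesilylation of the enol ether in the slightly acidic medium.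
Fallback, from 20 back to 21 by known reactions on the same disconnection: N-iodosuccinimide in THF converts the enol ether into the α-iodo ketone F1. Iodine-atom-transfer radical cyclisation (catalytic Bu3SnSnBu3, visible light, benzene) closes ring A 6-endo at the isopropenyl group to the tertiary iodide F2. AgOSO2CF3 with 2,6-di-tert-butylpyridine in CH2Cl2 at low temperature ionises F2, and the tert-butyl carbonate closes to 21 with loss of isobutene.

**Step 6.** The rearrangement of this crowded dienyl ester needs the isopropenyl group axial and may be slow. Erosion of enolate geometry would give the C2 epimer, and poor facial discrimination by the controller would lower the enantiomeric purity.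
Fallback, from 12 back to 14: silyl-trapping Ireland–Claisen conditions (LiN(iPr)2, Me3SiCl, THF with N,N'-dimethylpropyleneurea, −78 °C to rt, the additive giving the same enolate geometry) should deliver the racemic acid F3 with the required relative configuration. Resolution as the 1-phenylethylammonium salt F4 (amine of the handedness that delivers the (2S,3R) acid) by fractional crystallisation, then acidification, returns 14.

**Step 7.** Addition to the hindered lithium carboxylate may stall, leaving time for α-deprotonation and loss of configuration at C2, or the ketone may be released early and add a second methyl.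
Fallback, from 14 back to 16: coupling with N,O-dimethylhydroxylamine hydrochloride (carbodiimide, 1-hydroxybenzotriazole, iPr2NEt) gives the Weinreb amide F5, and MeMgBr in THF at 0 °C converts it into 16 through the stable chelate.

**Step 17.** Competitive reduction of the C3 ketone by 9-BBN may accompany the slow hydroboration of a vinyl group on a quaternary carbon, giving mixtures at the ketone oxidation level.
Fallback, from 23 back to 32: NaBH4 in MeOH reduces the ketone on purpose to the secondary alcohol F6. Hydroboration with excess 9-BBN and the same Suzuki coupling with 30 give the coupled alcohol F7, and Dess–Martin periodinane restores the ketone of 32.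

**Step 19.** Geometric control in the chromate shift may be poor and give E/Z mixtures. Ionisation of the tertiary allylic chromate with proton loss to dienes is the other risk.
Fallback, from 33 back to 34: O3ReOSiPh3 (catalytic, Et2O, low temperature) transposes the tertiary allylic alcohol reversibly to the primary allylic alcohol F8, so the alkene geometry comes under thermodynamic control. MnO2 in CH2Cl2 then oxidises the allylic alcohol to 34 without acid.

## Further compounds

F1 | step 11 | tert-butyl [(2R,3S)-6-[(tert-butyldimethylsilyl)oxy]-2-ethenyl-3-(iodoacetyl)-2-(prop-1-en-2-yl)hexyl] carbonate | C=C[C@@](C(C)=C)(COC(=O)OC(C)(C)C)[C@H](CCCO[Si](C)(C)C(C)(C)C)C(=O)CI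
F2 | step 11 | tertiary iodide: ring A closed, iodine and methyl on C6 (either epimer), Boc carbonate on the C1 CH2O | C=C[C@@]1(COC(=O)OC(C)(C)C)[C@H](CCCO[Si](C)(C)C(C)(C)C)C(=O)CCC1(C)I
F3 | step 6 | racemic acid, (2S,3R) and (2R,3S) enantiomers of 14 | C=C[C@@](C(C)=C)(COCc1ccc(OC)cc1)[C@H](CCCO[Si](C)(C)C(C)(C)C)C(=O)O.C=C[C@](C(C)=C)(COCc1ccc(OC)cc1)[C@@H](CCCO[Si](C)(C)C(C)(C)C)C(=O)O
F4 | step 6 | 1-phenylethylammonium salt of 14 (the structure does not show the hand of the amine) | C=C[C@@](C(C)=C)(COCc1ccc(OC)cc1)[C@H](CCCO[Si](C)(C)C(C)(C)C)C(=O)[O-].CC([NH3+])c1ccccc1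
F5 | step 7 | N-methoxy-N-methyl amide of 14 | C=C[C@@](C(C)=C)(COCc1ccc(OC)cc1)[C@H](CCCO[Si](C)(C)C(C)(C)C)C(=O)N(C)OC
F6 | step 17 | C3 alcohol of 23 (C3 epimers) | C=C[C@@]1(CO[Si]2(C(C)(C)C)C(C)(C)C)[C@H](CCCO[Si](C)(C)C(C)(C)C)C(O)CC[C@]1(C)O2
F7 | step 17 | C3 alcohol of 32 (C3 epimers) | CC(C)=CCC/C(C)=C/[C@H](O[Si](C)(C)C(C)(C)C)C/C(C)=C/CC[C@@]1(CO[Si]2(C(C)(C)C)C(C)(C)C)[C@H](CCCO[Si](C)(C)C(C)(C)C)C(O)CC[C@]1(C)O2
F8 | step 19 | (2Z)-primary allylic alcohol corresponding to 34 (CH2OH in place of CHO) | CC(C)=CCC/C(C)=C/[C@H](O[Si](C)(C)C(C)(C)C)C/C(C)=C/CC[C@@]1(CO[Si]2(C(C)(C)C)C(C)(C)C)[C@H](CCCO[Si](C)(C)C(C)(C)C)/C(=C(/C)CO)CC[C@]1(C)O2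
A1 | alternative 1 | 3-[2-(3-oxobutyl)-1,3-dioxolan-2-yl]propanoic acid | CC(=O)CCC1(CCC(=O)O)OCCO1
A2 | alternative 1 | cis-fused bicyclic β-lactone with C3 ketal | O=C1O[C@@]2(C)CCC3(OCCO3)C[C@@H]12
A3 | alternative 2 | enyne acetonide (C1 vinyl, C6 pent-3-ynyl) | COc1ccc(cc1)COCC[C@]2(C=C)COC(C)(C)O[C@@]2(C)CCC#CC
A4 | alternative 2 | bicyclo[4.3.0]nonenone | COc3ccc(cc3)COCC[C@@]1(COC(C)(C)O2)[C@@H]4CC(=O)C(C)=C4CC[C@@]12C
A5 | alternative 3 | bromomethylsilyl ether of the 4-hydroxy-4-methylcyclohexenone | O1CCOC1CCC2=CC(=O)CC[C@]2(C)O[Si](C)(C)CBr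
A6 | alternative 3 | cis-fused oxasilolane ketone | O1CCOC1CC[C@@]2(C[Si](C)(C)O3)CC(=O)CC[C@@]23C
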